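**Strategy.** Ring A and ring B are both opened, at C1–C2 and at the ring-fusion bond C5–C10 (drimane numbering). The C1 oxygen and the formyl carbon C12, 1,5-related across C10–C9–C8, are tied together as a cyclic enol acetal. In the key step Me2AlCl opens this monocyclic 2-methoxy-3-dienylidene-3,4-dihydro-2H-pyran to an aluminium (Z)-enolate and a methoxypentadienyl cation. The enolate carbon C10 bonds to C5 (ring B, quaternary C10, trans ring fusion), and the freed C1 aldehyde is trapped by the (Z)-vinylsilane carbon C2 (ring A). The precursor comes from an asymmetric hetero-Diels–Alder adduct and a vinyllithium.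

Key step: step 8

Assumption: the enantiomer of the chromium catalyst in step 5 is the one that gives the (4S)-cycloadduct 10; every later stereocentre follows from this centre (C9 of the target).

Step 1
Reactants: 1 3-chloro-3-methylbut-1-yne; 2 ethynyl(trimethyl)silane
Product: 3 (3,3-dimethylpenta-1,4-diyn-1-yl)trimethylsilane
Conditions: 2, EtMgBr, THF, 0 °C to rt; then CuCl (5 mol %), 1, 40 °C
Reagents that add atoms: none
Why: Copper-catalysed substitution of the tertiary propargylic chloride by the alkynyl Grignard reagent should give the skipped diyne, whose quaternary carbon is C4 with both methyl groups.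

Step 2
Reactants: 3 (3,3-dimethylpenta-1,4-diyn-1-yl)trimethylsilane
Product: 4 [(4E)-5-iodo-3,3-dimethylpent-4-en-1-yn-1-yl]trimethylsilane
Conditions: Cp2Zr(H)Cl (1.05 equiv), THF, rt; then I2, 0 °C
Reagents that add atoms: iodine (II)
Why: syn-Hydrozirconation of the terminal alkyne (the silylalkyne reacts more slowly) and iodinolysis with retention should give the (E)-vinyl iodide.

Step 3
Reactants: 4 [(4E)-5-iodo-3,3-dimethylpent-4-en-1-yn-1-yl]trimethylsilane
Product: 5 [(1Z,4E)-5-iodo-3,3-dimethylpenta-1,4-dien-1-yl]trimethylsilane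
Conditions: (c-C6H11)2BH, THF, 0 °C; then AcOH, rt
Reagents that add atoms: none
Why: syn-Hydroboration of the silylalkyne and protonolysis of the C–B bond with retention is the standard entry to (Z)-vinylsilanes; the hindered vinyl iodide should not react.

Step 4
Reactants: 6 {[tert-butyl(dimethyl)silyl]oxy}acetaldehyde; 7 2-(triphenylphosphoranylidene)propanal
Product: 8 (2E)-4-{[tert-butyl(dimethyl)silyl]oxy}-2-methylbut-2-enal
Conditions: PhMe, 80 °C
Reagents that add atoms: none
Why: Wittig olefination with the stabilised α-methyl ylide should give the (E)-enal that carries C1, C10 with its methyl group, C9 and C11.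

Step 5
Reactants: 8 (2E)-4-{[tert-butyl(dimethyl)silyl]oxy}-2-methylbut-2-enal; 9 ethyl vinyl ether
Product: 11 (3S)-3-({[tert-butyl(dimethyl)silyl]oxy}methyl)-2-methylpentanedial (C2 epimers), via cycloadduct 10 (not isolated)
Conditions: CrCl(C27H29NO2) (5 mol %; trivalent chromium with the tridentate Schiff base of enantiopure cis-1-aminoindan-2-ol and 3-(1-adamantyl)-2-hydroxy-5-methylbenzaldehyde), 4 Å MS, 9 (10 equiv), rt; then 0.1 M aq. oxalic acid, THF, 0 °C
Reagents that add atoms: water (O)
Why: The catalytic asymmetric inverse-electron-demand hetero-Diels–Alder reaction sets C9 by catalyst-controlled face selection on the enal, and mild hydrolysis of the cyclic enol acetal frees the 1,5-dialdehyde without touching C9.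

Step 6
Reactants: 11 (3S)-3-({[tert-butyl(dimethyl)silyl]oxy}methyl)-2-methylpentanedial
Product: 14 (4R)-4-({[tert-butyl(dimethyl)silyl]oxy}methyl)-5-methyl-4H-pyran-3-carbaldehyde, via enaminal 12 (not isolated), via lactol 13 (not isolated)
Conditions: t-BuOCH(NMe2)2, THF, 50 °C; then AcOH–H2O, rt; then PPTS (cat.), 4 Å MS, PhMe, 80 °C
Reagents that add atoms: tert-butoxybis(dimethylamino)methane (CN(C)C(OC(C)(C)C)N(C)C); water (O)
Why: Bredereck aminomethylenation can occur only at the CH2 group next to the unbranched aldehyde and adds C7; hydrolysis, lactol formation on the branched aldehyde and dehydration should give the 4H-pyran, whose C1=C10 enol ether has its oxygen held cis to C9 by the ring.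

Step 7
Reactants: 5 [(1Z,4E)-5-iodo-3,3-dimethylpenta-1,4-dien-1-yl]trimethylsilane; 14 (4R)-4-({[tert-butyl(dimethyl)silyl]oxy}methyl)-5-methyl-4H-pyran-3-carbaldehyde
Product: 17 (4R)-4-({[tert-butyl(dimethyl)silyl]oxy}methyl)-3-[(2E,5Z)-4,4-dimethyl-6-(trimethylsilyl)hexa-2,5-dien-1-ylidene]-2-methoxy-5-methyl-3,4-dihydro-2H-pyran (C2 epimers and exocyclic alkene isomers), via vinyllithium 15 (not isolated), via carbinol 16 (not isolated)
Conditions: 5, t-BuLi (2.1 equiv), Et2O, −78 °C; 14, −78 °C; then AcOH (1 equiv), MeOH, PPTS (cat.), −20 °C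
Reagents that add atoms: methanol (CO)
Why: Iodine–lithium exchange with retention and 1,2-addition to the vinylogous formate aldehyde give a doubly allylic carbinol; its acid-induced SN1' methanolysis at the oxocarbenium carbon should give the cyclic enol acetal, whose C2 configuration and exocyclic alkene geometry do not matter.

Step 8
Reactants: 17 (4R)-4-({[tert-butyl(dimethyl)silyl]oxy}methyl)-3-[(2E,5Z)-4,4-dimethyl-6-(trimethylsilyl)hexa-2,5-dien-1-ylidene]-2-methoxy-5-methyl-3,4-dihydro-2H-pyran
Product: 19 11-(tert-butyldimethylsilyloxy)-12-methoxydrima-2,6,8(12)-trien-1-ol (5α-H; 9α-H; 10β-methyl; C1 epimers), via monocyclic aldehyde 18 (not isolated)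
Conditions: Me2AlCl (2.2 equiv), CH2Cl2, −78 to −30 °C; aq. NaHCO3
Reagents that add atoms: none
Why: Proposed new method: Me2AlCl should cleave the endocyclic C12–O bond of the cyclic enol acetal to an aluminium (Z)-enolate of the C1 aldehyde and a 1-methoxypentadienyl cation in which the C8–C7 bond can rotate, so that both acetal epimers and both alkylidene isomers of 17 converge; the closest known reaction type is the Petasis–Ferrier/Ferrier O→C rearrangement of cyclic enol acetals, here in a vinylogous sense and coupled to a vinylsilane-terminated carbonyl cyclisation. Ring B then closes by C-alkylation of the enolate carbon C10 at the δ-terminus C5 (6-endo with respect to C5=C6; the only other C–C closures would give four-membered rings and return at oxygen is reversible), and ring A closes by 6-endo ipso attack of the (Z)-vinylsilane carbon C2 on the aluminium-bound aldehyde C1 with loss of Me3SiCl. C10 and C5 are set in a chair-like transition state: the enolate oxygen, fixed cis to C9 by its origin in the ring, imposes A(1,3) strain that puts H-9 in the enolate plane and the C9 side chain anti to the new bond, so C1 is equatorial and the methyl group axial on ring B, while the (E)-C5=C6 bond places the tert-alkyl group equatorial, which gives the trans ring fusion (5α-H, 10β-methyl) relative to C9. C1 is not controlled (the axial 1α-alcohol is expected to predominate) and is corrected in steps 9 and 10. The step needs 1,6-C-alkylation to outrun attack of the weakly nucleophilic vinylsilane on the cation, which the far higher nucleophilicity of the enolate should secure, and it needs ring opening before C–C bond formation, which is enforced because the intact planar pyranyl cation cannot reach C5 with C10.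

Step 9
Reactants: 19 11-(tert-butyldimethylsilyloxy)-12-methoxydrima-2,6,8(12)-trien-1-ol
Product: 20 11-(tert-butyldimethylsilyloxy)-12-methoxydrima-6,8(12)-dien-1-one
Conditions: (C5Ph5)Ru(CO)2Cl (2 mol %), t-BuOK (3 mol %), PhMe, 40 °C
Reagents that add atoms: none
Why: Ruthenium-catalysed redox isomerisation of the allylic alcohol (alkoxide β-hydride elimination, then conjugate hydride return) should turn both C1 epimers into one saturated ketone and remove the ring A double bond in the same operation.

Step 10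
Reactants: 20 11-(tert-butyldimethylsilyloxy)-12-methoxydrima-6,8(12)-dien-1-one
Product: 21 11-(tert-butyldimethylsilyloxy)-12-methoxydrima-6,8(12)-dien-1β-ol
Conditions: NaBH4, MeOH–THF, −20 °C
Reagents that add atoms: none
Why: Hydride should attack the C1 ketone from the α face (axial attack, away from the β-methyl group on C10 and the β side chain on C9) and give the equatorial 1β-alcohol.

Step 11
Reactants: 22 4-(methoxymethoxy)benzaldehyde; 23 malonic acid
Product: 24 (2E)-3-[4-(methoxymethoxy)phenyl]prop-2-enoic acid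
Conditions: pyridine, piperidine (cat.), 90 °C
Reagents that add atoms: none
Why: Knoevenagel–Doebner condensation with decarboxylation should give the (E)-cinnamic acid with the phenol masked as an acid-labile acetal.

Step 12
Reactants: 21 11-(tert-butyldimethylsilyloxy)-12-methoxydrima-6,8(12)-dien-1β-ol; 24 (2E)-3-[4-(methoxymethoxy)phenyl]prop-2-enoic acid
Product: 25 11-(tert-butyldimethylsilyloxy)-12-methoxy-1β-{(2E)-3-[4-(methoxymethoxy)phenyl]prop-2-enoyloxy}drima-6,8(12)-diene
Conditions: 24, 2,4,6-Cl3C6H2COCl, Et3N, THF, rt; then 21, DMAP, PhMe, 60 °C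
Reagents that add atoms: none
Why: Yamaguchi esterification through the mixed anhydride is suited to the hindered secondary alcohol, and the basic medium leaves the dienol ether intact.

Step 13
Reactants: 25 11-(tert-butyldimethylsilyloxy)-12-methoxy-1β-{(2E)-3-[4-(methoxymethoxy)phenyl]prop-2-enoyloxy}drima-6,8(12)-diene
Product: 26 12-methoxy-1β-{(2E)-3-[4-(methoxymethoxy)phenyl]prop-2-enoyloxy}drima-6,8(12)-dien-11-ol
Conditions: Bu4NF, AcOH, THF, 0 °C to rt
Reagents that add atoms: none
Why: Buffered fluoride cleaves the primary silyl ether while the dienol ether (acid-labile) and the ester (prone to migration under basic conditions) should survive.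

Step 14
Reactants: 26 12-methoxy-1β-{(2E)-3-[4-(methoxymethoxy)phenyl]prop-2-enoyloxy}drima-6,8(12)-dien-11-ol
Product: 27 12-methoxy-1β-{(2E)-3-[4-(methoxymethoxy)phenyl]prop-2-enoyloxy}drima-6,8(12)-dien-11-al
Conditions: Dess–Martin periodinane, pyridine, CH2Cl2, 0 °C
Reagents that add atoms: none
Why: Buffered Dess–Martin oxidation gives the C11 aldehyde while C12 is still masked, so no hydroxy-aldehyde that could close to a lactol and over-oxidise is ever present.

Step 15
Reactants: 27 12-methoxy-1β-{(2E)-3-[4-(methoxymethoxy)phenyl]prop-2-enoyloxy}drima-6,8(12)-dien-11-al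
Product: 28 1β-{[(2E)-3-(4-hydroxyphenyl)prop-2-enoyl]oxy}drim-7-ene-11,12-dial (target CNP0187624.1)
Conditions: CF3CO2H–H2O–CH2Cl2 (2:1:8), 0 °C to rt
Reagents that add atoms: water (O)
Why: Aqueous acid hydrolyses the dienol ether by protonation at C6 to the conjugated C7=C8 enal and removes the methoxymethyl group; acidic conditions should not epimerise C9.

**Compound list**

1 | 3-chloro-3-methylbut-1-yne | C#CC(C)(C)Cl | starting material
2 | ethynyl(trimethyl)silane | C#C[Si](C)(C)C | starting material
3 | (3,3-dimethylpenta-1,4-diyn-1-yl)trimethylsilane | C#CC(C)(C)C#C[Si](C)(C)C | intermediate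
4 | [(4E)-5-iodo-3,3-dimethylpent-4-en-1-yn-1-yl]trimethylsilane | I/C=C/C(C)(C)C#C[Si](C)(C)C | intermediate
5 | [(1Z,4E)-5-iodo-3,3-dimethylpenta-1,4-dien-1-yl]trimethylsilane | I/C=C/C(C)(C)/C=C\[Si](C)(C)C | intermediate
6 | {[tert-butyl(dimethyl)silyl]oxy}acetaldehyde | O=CCO[Si](C)(C)C(C)(C)C | starting material
7 | 2-(triphenylphosphoranylidene)propanal | CC(C=O)=P(c1ccccc1)(c1ccccc1)c1ccccc1 | starting material
8 | (2E)-4-{[tert-butyl(dimethyl)silyl]oxy}-2-methylbut-2-enal | O=C/C(C)=C/CO[Si](C)(C)C(C)(C)C | intermediate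
9 | ethyl vinyl ether | C=COCC | starting material
10 | (4S)-4-({[tert-butyl(dimethyl)silyl]oxy}methyl)-2-ethoxy-5-methyl-3,4-dihydro-2H-pyran (C2 epimers) | CCOC1C[C@H](CO[Si](C)(C)C(C)(C)C)C(C)=CO1 | intermediate
11 | (3S)-3-({[tert-butyl(dimethyl)silyl]oxy}methyl)-2-methylpentanedial (C2 epimers) | O=CC[C@H](CO[Si](C)(C)C(C)(C)C)C(C)C=O | intermediate
12 | (3R)-3-({[tert-butyl(dimethyl)silyl]oxy}methyl)-2-[(dimethylamino)methylidene]-4-methylpentanedial | CN(C)C=C(C=O)[C@H](CO[Si](C)(C)C(C)(C)C)C(C)C=O | intermediate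
13 | (4R)-4-({[tert-butyl(dimethyl)silyl]oxy}methyl)-6-hydroxy-5-methyl-5,6-dihydro-4H-pyran-3-carbaldehyde | O=CC1=COC(O)C(C)[C@H]1CO[Si](C)(C)C(C)(C)C | intermediate
14 | (4R)-4-({[tert-butyl(dimethyl)silyl]oxy}methyl)-5-methyl-4H-pyran-3-carbaldehyde | O=CC1=COC=C(C)[C@H]1CO[Si](C)(C)C(C)(C)C | intermediate
15 | [(1E,4Z)-3,3-dimethyl-5-(trimethylsilyl)penta-1,4-dien-1-yl]lithium | [Li]/C=C/C(C)(C)/C=C\[Si](C)(C)C | intermediate
16 | (2E,5Z)-1-[(4R)-4-({[tert-butyl(dimethyl)silyl]oxy}methyl)-5-methyl-4H-pyran-3-yl]-4,4-dimethyl-6-(trimethylsilyl)hexa-2,5-dien-1-ol (C1 epimers) | OC(/C=C/C(C)(C)/C=C\[Si](C)(C)C)C1=COC=C(C)[C@H]1CO[Si](C)(C)C(C)(C)C | intermediate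
17 | (4R)-4-({[tert-butyl(dimethyl)silyl]oxy}methyl)-3-[(2E,5Z)-4,4-dimethyl-6-(trimethylsilyl)hexa-2,5-dien-1-ylidene]-2-methoxy-5-methyl-3,4-dihydro-2H-pyran (C2 epimers; exocyclic alkene isomers) | COC1OC=C(C)[C@@H](CO[Si](C)(C)C(C)(C)C)C1=C/C=C/C(C)(C)/C=C\[Si](C)(C)C | intermediate
18 | 6-({[tert-butyl(dimethyl)silyl]oxy}methyl)-5-(methoxymethylidene)-1-methyl-2-[(3Z)-2-methyl-4-(trimethylsilyl)but-3-en-2-yl]cyclohex-3-ene-1-carbaldehyde (ring B closed; aluminium-bound in the flask) | O=C[C@]1(C)[C@@H](CO[Si](C)(C)C(C)(C)C)C(=COC)C=C[C@H]1C(C)(C)/C=C\[Si](C)(C)C | intermediate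
19 | 11-(tert-butyldimethylsilyloxy)-12-methoxydrima-2,6,8(12)-trien-1-ol (5α-H; 9α-H; 10β-methyl; C1 epimers) | CC1(C)C=CC(O)[C@]2(C)[C@@H](CO[Si](C)(C)C(C)(C)C)C(=COC)C=C[C@@H]12 | intermediate
20 | 11-(tert-butyldimethylsilyloxy)-12-methoxydrima-6,8(12)-dien-1-one | CC1(C)CCC(=O)[C@]2(C)[C@@H](CO[Si](C)(C)C(C)(C)C)C(=COC)C=C[C@@H]12 | intermediate
21 | 11-(tert-butyldimethylsilyloxy)-12-methoxydrima-6,8(12)-dien-1β-ol | CC1(C)CC[C@@H](O)[C@]2(C)[C@@H](CO[Si](C)(C)C(C)(C)C)C(=COC)C=C[C@@H]12 | intermediate
22 | 4-(methoxymethoxy)benzaldehyde | COCOc1ccc(C=O)cc1 | starting material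
23 | malonic acid | OC(=O)CC(=O)O | starting material
24 | (2E)-3-[4-(methoxymethoxy)phenyl]prop-2-enoic acid | COCOc1ccc(/C=C/C(=O)O)cc1 | intermediate
25 | 11-(tert-butyldimethylsilyloxy)-12-methoxy-1β-{(2E)-3-[4-(methoxymethoxy)phenyl]prop-2-enoyloxy}drima-6,8(12)-diene | CC1(C)CC[C@@H](OC(=O)/C=C/c2ccc(OCOC)cc2)[C@]2(C)[C@@H](CO[Si](C)(C)C(C)(C)C)C(=COC)C=C[C@@H]12 | intermediate
26 | 12-methoxy-1β-{(2E)-3-[4-(methoxymethoxy)phenyl]prop-2-enoyloxy}drima-6,8(12)-dien-11-ol | CC1(C)CC[C@@H](OC(=O)/C=C/c2ccc(OCOC)cc2)[C@]2(C)[C@@H](CO)C(=COC)C=C[C@@H]12 | intermediate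
27 | 12-methoxy-1β-{(2E)-3-[4-(methoxymethoxy)phenyl]prop-2-enoyloxy}drima-6,8(12)-dien-11-al | CC1(C)CC[C@@H](OC(=O)/C=C/c2ccc(OCOC)cc2)[C@]2(C)[C@@H](C=O)C(=COC)C=C[C@@H]12 | intermediate
28 | 1β-{[(2E)-3-(4-hydroxyphenyl)prop-2-enoyl]oxy}drim-7-ene-11,12-dial | CC1(C)CC[C@@H](OC(=O)/C=C/c2ccc(O)cc2)[C@]2(C)[C@@H](C=O)C(C=O)=CC[C@@H]12 | target

Total step count: 15. Longest linear sequence: 11 steps (steps 1–3, 7–10 and 12–15; the branch through steps 4–6 is equally long).

**Steps most likely to fail**

1. Step 8 (Proposed new method). After ring opening, the ion pair may simply re-close at oxygen or collapse to a cyclobutane. The vinylsilane may also add to the pentadienyl cation before the enolate does, so that the 1,6 C–C bond never forms, or the enolate may lose its geometry and erode the ring-fusion selectivity. Fallback with known reactions, run stepwise from 17 and returning at 19: mild aqueous acid (oxalic acid, wet THF) would give the open-chain aldehyde-dienal F1. Silylation of the enolisable C1 aldehyde (t-BuMe2SiOTf, Et3N) would give the silyl enol ether F2. A Lewis-acid-mediated intramolecular vinylogous Mukaiyama–Michael addition (EtAlCl2, CH2Cl2, −78 °C) would close ring B to the monocyclic dialdehyde F3 after aqueous work-up. A separate SnCl4-mediated vinylsilane–aldehyde cyclisation would close ring A to the allylic alcohol F4. Acetalisation of the enal (HC(OMe)3, MeOH, PPTS) to the dimethyl acetal F5 and elimination of methanol (Me3SiOTf, i-Pr2NEt; then K2CO3, MeOH) would return to 19. Because the enol-ether geometry of F2 is not fixed by a ring, lower selectivity at C10 and a separation of diastereomers must be expected on this path.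

2. Step 6. The free dialdehyde 11 may self-condense under the basic aminomethylenation, the lactol 13 may dehydrate incompletely, and the electron-rich 4H-pyran may oxidise in air. Fallback from 10 (isolated instead of hydrolysed), returning at 14: Me3SiOTf with i-Pr2NEt would eliminate ethanol from the cyclic acetal to give the 4H-pyran F6. Vilsmeier–Haack formylation (POCl3, DMF, 0 °C; aq. NaOAc) at the unsubstituted enol-ether carbon would then give 14 without passing through the open dialdehyde.

3. Step 9. The hindered cyclic allylic alkoxide may not complete the hydride return, or the ruthenium hydride may shift the dienol ether double bonds. Fallback from 19, returning at 20: Dess–Martin oxidation with pyridine buffer would give the enone F7, and conjugate reduction with [(Ph3P)CuH]6 (PhH, rt) would give 20.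

Further compounds
F1 | step 8 | (2E,4E)-2-[(2R)-1-{[tert-butyl(dimethyl)silyl]oxy}-3-methyl-4-oxobutan-2-yl]-6,6-dimethyl-8-(trimethylsilyl)octa-2,4,7-trienal (7Z; C3 epimers of the side chain) | O=CC(C)[C@@H](CO[Si](C)(C)C(C)(C)C)/C(C=O)=C\C=C\C(C)(C)/C=C\[Si](C)(C)C
F2 | step 8 | tert-butyldimethylsilyl enol ether of the C1 aldehyde of F1 (enol ether isomers) | CC(=CO[Si](C)(C)C(C)(C)C)[C@@H](CO[Si](C)(C)C(C)(C)C)/C(C=O)=C\C=C\C(C)(C)/C=C\[Si](C)(C)C
F3 | step 8 | 6-({[tert-butyl(dimethyl)silyl]oxy}methyl)-1-methyl-2-[(3Z)-2-methyl-4-(trimethylsilyl)but-3-en-2-yl]cyclohex-4-ene-1,5-dicarbaldehyde | O=C[C@]1(C)[C@@H](CO[Si](C)(C)C(C)(C)C)C(C=O)=CC[C@H]1C(C)(C)/C=C\[Si](C)(C)C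
F4 | step 8 | 11-(tert-butyldimethylsilyloxy)-1-hydroxydrima-2,7-dien-12-al (C1 epimers) | CC1(C)C=CC(O)[C@]2(C)[C@@H](CO[Si](C)(C)C(C)(C)C)C(C=O)=CC[C@@H]12
F5 | step 8 | 11-(tert-butyldimethylsilyloxy)-12,12-dimethoxydrima-2,7-dien-1-ol (C1 epimers) | CC1(C)C=CC(O)[C@]2(C)[C@@H](CO[Si](C)(C)C(C)(C)C)C(C(OC)OC)=CC[C@@H]12
F6 | step 6 | (4S)-4-({[tert-butyl(dimethyl)silyl]oxy}methyl)-3-methyl-4H-pyran | CC1=COC=C[C@@H]1CO[Si](C)(C)C(C)(C)C
F7 | step 9 | 11-(tert-butyldimethylsilyloxy)-12-methoxydrima-2,6,8(12)-trien-1-one | CC1(C)C=CC(=O)[C@]2(C)[C@@H](CO[Si](C)(C)C(C)(C)C)C(=COC)C=C[C@@H]12
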